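**Strategy.** Everything rests on disconnecting ring C at C4–C4a. A β-aryloxyacrylic acid that already carries all the ring oxygens (O3 as a methoxymethyl ether, O5 and O7 as benzyl ethers) is activated as a mixed anhydride and acylates ring A intramolecularly, closing the pyranone in one operation. The step exploits C4a, flanked by the oxygen-bearing C5 and C8a and para to C7–O: a highly activated carbon of the symmetric phloroglucinol-type ring A and the only one the tethered acyl carbon C4 can reach. Masking O3 orthogonally to the benzyl ethers lets hydrogenolysis free only the 5- and 7-hydroxyls, so the non-chelated 7-OH can be prenylated selectively before mild acid releases the 3-OH.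

Key step: step 6

Remark on the chemistry: the alkene geometry of 6, 8 and 9 is drawn as the isomer expected from chelation-controlled sulfonylation and substitution with retention (ester or carboxyl cis to the C3 oxygen). A minor geometric isomer is tolerated, because the push-pull alkene can equilibrate under the acid of step 6.

Step 1
Reactants: 1 methyl glycolate
Product: 2 methyl 2-(methoxymethoxy)acetate
Conditions: MOMCl, iPr2NEt, CH2Cl2, 0 °C → rt
Reagents that add atoms: chloromethyl methyl ether, COCCl
Why: O-alkylation of the primary alcohol by the α-chloro ether under a hindered amine base (methoxymethyl acetal protection) should leave the ester untouched and give an ether that tolerates enolate chemistry, hydroxide and hydrogenolysis.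

Step 2
Reactants: 2 methyl 2-(methoxymethoxy)acetate; 3 4-methoxybenzoyl chloride
Product: 5 methyl 2-(methoxymethoxy)-3-(4-methoxyphenyl)-3-oxopropanoate (racemic), via lithium enolate 4 (not isolated)
Conditions: 2 (2.1 equiv), LiN(iPr)2 (2.1 equiv), THF, −78 °C; then 3 (1.0 equiv), −78 → −40 °C; AcOH quench
Reagents that add atoms: none
Why: Crossed Claisen-type C-acylation of the chelated lithium glycolate enolate by the aroyl chloride should give the β-keto ester, the second equivalent of enolate taking up the acidic C2 proton of the product so that double acylation is suppressed; the C2 stereocentre forms racemic and is erased in step 3.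

Step 3
Reactants: 5 methyl 2-(methoxymethoxy)-3-(4-methoxyphenyl)-3-oxopropanoate
Product: 6 methyl (E)-2-(methoxymethoxy)-3-(4-methoxyphenyl)-3-(tosyloxy)prop-2-enoate (ester cis to the tosyloxy group)
Conditions: TsCl, TMEDA, LiCl, MeCN, 0 °C → rt
Reagents that add atoms: p-toluenesulfonyl chloride, Cc1ccc(S(=O)(=O)Cl)cc1
Why: Stereodefined enol tosylation, in which O-sulfonylation of the lithium-chelated enolate of the β-keto ester should trap the enol with ester and sulfonate cis and turn C3 into an electrophilic vinylogous sulfonate carbon.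

Step 4
Reactants: 6 methyl (E)-2-(methoxymethoxy)-3-(4-methoxyphenyl)-3-(tosyloxy)prop-2-enoate; 7 3,5-bis(benzyloxy)phenol
Product: 8 methyl (E)-3-[3,5-bis(benzyloxy)phenoxy]-2-(methoxymethoxy)-3-(4-methoxyphenyl)prop-2-enoate (ester cis to the aryloxy group)
Conditions: Cs2CO3, DMF, 25 → 60 °C
Reagents that add atoms: none
Why: Nucleophilic vinylic substitution by addition–elimination, in which the phenoxide adds to C3 of the β-sulfonyloxy acrylate and the ester-stabilised carbanion expels tosylate, should proceed mainly with retention and place the aryloxy group cis to the ester.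

Step 5
Reactants: 8 methyl (E)-3-[3,5-bis(benzyloxy)phenoxy]-2-(methoxymethoxy)-3-(4-methoxyphenyl)prop-2-enoate
Product: 9 (E)-3-[3,5-bis(benzyloxy)phenoxy]-2-(methoxymethoxy)-3-(4-methoxyphenyl)prop-2-enoic acid
Conditions: LiOH·H2O, THF/MeOH/H2O, rt → 40 °C; then cold 1 M HCl to pH 4
Reagents that add atoms: lithium hydroxide, [Li+].[OH-]
Why: Saponification by acyl–oxygen cleavage should be clean because the α-alkoxy donor and the fully substituted β-carbon disfavour conjugate attack, the benzyl ethers and the acetal are inert to hydroxide, and brief cold acidification avoids enol ether hydrolysis.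

Step 6
Reactants: 9 (E)-3-[3,5-bis(benzyloxy)phenoxy]-2-(methoxymethoxy)-3-(4-methoxyphenyl)prop-2-enoic acid
Product: 11 5,7-bis(benzyloxy)-3-(methoxymethoxy)-2-(4-methoxyphenyl)-4H-chromen-4-one, via mixed trifluoroacetic anhydride 10 (not isolated)
Conditions: (CF3CO)2O (1.5 equiv), CH2Cl2, 0 °C → rt; aq. NaHCO3 quench
Reagents that add atoms: none
Why: Trifluoroacetic anhydride converts the acid into mixed anhydride 10, whose acyl carbon (future C4) is attacked, as such or as the derived acylium ion, by the ring A carbon ortho to the enol ether oxygen (future C4a), and loss of a proton from the arenium ion restores aromaticity. The closest known reaction type is the intramolecular Friedel–Crafts acylation of β-aryloxyacrylic and β-aryloxycinnamic acids to chromones and flavones. Ring C closes as a six-membered ring by electrophilic aromatic substitution, with the C4a–C8a arene bond inside the new ring (endo) and the acyl C=O outside it (exo). No stereocentre is formed; the closure only needs the carboxyl cis to the aryloxy group across C2=C3, as in (E)-acid 9, and any trans isomer can reach that geometry by acid-mediated rotation of the push-pull alkene through its C2-protonated oxocarbenium form. Site selectivity is secured by the substrate: the two ortho carbons of ring A are equivalent by symmetry, each lies between two oxygen-bearing carbons and para to the third, the equally activated carbon between the benzyloxy groups cannot reach the tethered acyl group, and the product flavone is deactivated towards a second acylation. The dilute trifluoroacetic acid released at 0 °C should spare the benzyl ethers and the methoxymethyl acetal.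

Step 7
Reactants: 11 5,7-bis(benzyloxy)-3-(methoxymethoxy)-2-(4-methoxyphenyl)-4H-chromen-4-one
Product: 12 5,7-dihydroxy-3-(methoxymethoxy)-2-(4-methoxyphenyl)-4H-chromen-4-one
Conditions: H2 (1 atm), Pd/C, THF/MeOH, rt
Reagents that add atoms: none
Why: Heterogeneous hydrogenolysis of the two aryl benzyl ethers over palladium on carbon should leave the methoxymethyl acetal, the aryl methyl ether and the conjugated C2=C3 bond of the chromone untouched.

Step 8
Reactants: 12 5,7-dihydroxy-3-(methoxymethoxy)-2-(4-methoxyphenyl)-4H-chromen-4-one; 13 prenyl bromide (1-bromo-3-methylbut-2-ene)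
Product: 14 5-hydroxy-3-(methoxymethoxy)-2-(4-methoxyphenyl)-7-[(3-methylbut-2-en-1-yl)oxy]-4H-chromen-4-one
Conditions: 13 (1.1 equiv), K2CO3 (1.2 equiv), acetone, rt → 40 °C
Reagents that add atoms: none
Why: Williamson etherification under weak base should be selective for the 7-hydroxyl, because the 5-hydroxyl is held in a hydrogen bond to the C4 carbonyl and is far less acidic and nucleophilic, while O3 is blocked as the acetal.

Step 9
Reactants: 14 5-hydroxy-3-(methoxymethoxy)-2-(4-methoxyphenyl)-7-[(3-methylbut-2-en-1-yl)oxy]-4H-chromen-4-one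
Product: 15 3,5-dihydroxy-2-(4-methoxyphenyl)-7-[(3-methylbut-2-en-1-yl)oxy]-4H-chromen-4-one (target)
Conditions: HCl (0.5 M in MeOH), THF, 0 °C → rt
Reagents that add atoms: none
Why: Acid-catalysed methanolysis of the methoxymethyl acetal, eased by the good leaving-group ability of the flavonol oxygen, should release the 3-hydroxyl under conditions too mild to ionise the aryl prenyl ether or to add across its trisubstituted alkene.

**Compound list**

1 | methyl glycolate (methyl 2-hydroxyacetate) | COC(=O)CO | starting material
2 | methyl 2-(methoxymethoxy)acetate | COCOCC(=O)OC | intermediate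
3 | 4-methoxybenzoyl chloride | COc1ccc(C(=O)Cl)cc1 | starting material
4 | lithium enolate of 2 (lithium 1-methoxy-2-(methoxymethoxy)ethen-1-olate) | [Li+].[O-]C(OC)=COCOC | intermediate
5 | methyl 2-(methoxymethoxy)-3-(4-methoxyphenyl)-3-oxopropanoate (racemic) | COCOC(C(=O)OC)C(=O)c1ccc(OC)cc1 | intermediate
6 | methyl (E)-2-(methoxymethoxy)-3-(4-methoxyphenyl)-3-(tosyloxy)prop-2-enoate | COC(=O)/C(OCOC)=C(\OS(=O)(=O)c1ccc(C)cc1)c1ccc(OC)cc1 | intermediate
7 | 3,5-bis(benzyloxy)phenol | Oc1cc(OCc2ccccc2)cc(OCc2ccccc2)c1 | starting material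
8 | methyl (E)-3-[3,5-bis(benzyloxy)phenoxy]-2-(methoxymethoxy)-3-(4-methoxyphenyl)prop-2-enoate | COC(=O)/C(OCOC)=C(\Oc1cc(OCc2ccccc2)cc(OCc2ccccc2)c1)c1ccc(OC)cc1 | intermediate
9 | (E)-3-[3,5-bis(benzyloxy)phenoxy]-2-(methoxymethoxy)-3-(4-methoxyphenyl)prop-2-enoic acid | OC(=O)/C(OCOC)=C(\Oc1cc(OCc2ccccc2)cc(OCc2ccccc2)c1)c1ccc(OC)cc1 | intermediate
10 | mixed anhydride of 9 with trifluoroacetic acid | O=C(OC(=O)C(F)(F)F)/C(OCOC)=C(\Oc1cc(OCc2ccccc2)cc(OCc2ccccc2)c1)c1ccc(OC)cc1 | intermediate
11 | 5,7-bis(benzyloxy)-3-(methoxymethoxy)-2-(4-methoxyphenyl)-4H-chromen-4-one | COCOc1c(-c2ccc(OC)cc2)oc2cc(OCc3ccccc3)cc(OCc3ccccc3)c2c1=O | intermediate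
12 | 5,7-dihydroxy-3-(methoxymethoxy)-2-(4-methoxyphenyl)-4H-chromen-4-one | COCOc1c(-c2ccc(OC)cc2)oc2cc(O)cc(O)c2c1=O | intermediate
13 | prenyl bromide (1-bromo-3-methylbut-2-ene) | CC(C)=CCBr | starting material
14 | 5-hydroxy-3-(methoxymethoxy)-2-(4-methoxyphenyl)-7-[(3-methylbut-2-en-1-yl)oxy]-4H-chromen-4-one | COCOc1c(-c2ccc(OC)cc2)oc2cc(OCC=C(C)C)cc(O)c2c1=O | intermediate
15 | 3,5-dihydroxy-2-(4-methoxyphenyl)-7-[(3-methylbut-2-en-1-yl)oxy]-4H-chromen-4-one (no stereocentres) | COc1ccc(-c2oc3cc(OCC=C(C)C)cc(O)c3c(=O)c2O)cc1 | target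

**Step count.** Total: 9 steps. Longest linear sequence: 9 steps (1 → 15); compounds 3, 7 and 13 are purchased.

**Steps most likely to fail**

Step 6 (key step). The acid set free may cleave or acyl-exchange the acetal at O3, excess anhydride may trifluoroacetylate the electron-rich ring A intermolecularly, or a trans-configured acid may fail to isomerise under such mild acid. The fallback sets out from phenol 7 and acid chloride 3 and returns to the route at 11, closing ring C at O1–C2 instead. Ortho-C-acetylation of 7 by Fries rearrangement of its acetate (Ac2O, BF3·OEt2) would give 1-[2,4-bis(benzyloxy)-6-hydroxyphenyl]ethan-1-one F1. Aroylation of its dianion with 3 (LiN(SiMe3)2, THF; Baker–Venkataraman-type acyl transfer) would give 1-[2,4-bis(benzyloxy)-6-hydroxyphenyl]-3-(4-methoxyphenyl)propane-1,3-dione F2. Acid-catalysed cyclodehydration (p-TsOH, toluene, heat) would give 5,7-bis(benzyloxy)-2-(4-methoxyphenyl)-4H-chromen-4-one F3. Epoxidation of its C2=C3 bond with dimethyldioxirane would give racemic 2,3-epoxy-5,7-bis(benzyloxy)-2-(4-methoxyphenyl)chroman-4-one F4. Acid-induced isomerisation of the epoxide (p-TsOH, CH2Cl2) would give 5,7-bis(benzyloxy)-3-hydroxy-2-(4-methoxyphenyl)-4H-chromen-4-one F5. Protection of the 3-hydroxyl with MOMCl and iPr2NEt then delivers 11.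

Step 4. The phenoxide may attack sulfur instead of C3 (sulfonyl transfer that returns the keto ester enolate), or addition to the donor-substituted, fully substituted alkene may be too slow. The fallback sets out from keto ester 5 and returns at 8. The sodium enolate of 5 (NaH, THF) would be triflated with PhNTf2 to methyl (E)-2-(methoxymethoxy)-3-(4-methoxyphenyl)-3-{[(trifluoromethyl)sulfonyl]oxy}prop-2-enoate F6. F6 would then be coupled with phenol 7 under palladium catalysis (Pd2(dba)3, 2-(di-tert-butylphosphino)biphenyl, K3PO4, toluene, 80 °C). Oxidative addition of zerovalent palladium into the vinyl C–O bond and C–O reductive elimination replace the addition–elimination and should retain the alkene geometry.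

Step 9. While the acetal is cleaved, acid may ionise the aryl prenyl ether (loss of the prenyl group or its migration to C6 or C8) or add HCl or methanol across the alkene. The fallback sets out from 12 and returns at target 15, removing the acetal before the prenyl group is present. Methanolysis of 12 (HCl, MeOH, 50 °C) would give 3,5,7-trihydroxy-2-(4-methoxyphenyl)-4H-chromen-4-one F7. Peracetylation (Ac2O, pyridine) would give 2-(4-methoxyphenyl)-4-oxo-4H-chromene-3,5,7-triyl triacetate F8. Deacetylative alkylation with 13 (K2CO3, KI, acetone, reflux) exchanges the most labile 7-acetate and would give 2-(4-methoxyphenyl)-7-[(3-methylbut-2-en-1-yl)oxy]-4-oxo-4H-chromene-3,5-diyl diacetate F9. Mild methanolysis of the two remaining acetates (K2CO3, MeOH, rt) then gives 15.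

**Further compounds**

F1 | step 6 | 1-[2,4-bis(benzyloxy)-6-hydroxyphenyl]ethan-1-one | CC(=O)c1c(O)cc(OCc2ccccc2)cc1OCc1ccccc1
F2 | step 6 | 1-[2,4-bis(benzyloxy)-6-hydroxyphenyl]-3-(4-methoxyphenyl)propane-1,3-dione | COc1ccc(C(=O)CC(=O)c2c(O)cc(OCc3ccccc3)cc2OCc2ccccc2)cc1
F3 | step 6 | 5,7-bis(benzyloxy)-2-(4-methoxyphenyl)-4H-chromen-4-one | COc1ccc(-c2cc(=O)c3c(OCc4ccccc4)cc(OCc4ccccc4)cc3o2)cc1
F4 | step 6 | 2,3-epoxy-5,7-bis(benzyloxy)-2-(4-methoxyphenyl)chroman-4-one (racemic, one enantiomer drawn) | COc1ccc(cc1)[C@]12O[C@H]1C(=O)c1c(OCc3ccccc3)cc(OCc3ccccc3)cc1O2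
F5 | step 6 | 5,7-bis(benzyloxy)-3-hydroxy-2-(4-methoxyphenyl)-4H-chromen-4-one | COc1ccc(-c2oc3cc(OCc4ccccc4)cc(OCc4ccccc4)c3c(=O)c2O)cc1
F6 | step 4 | methyl (E)-2-(methoxymethoxy)-3-(4-methoxyphenyl)-3-{[(trifluoromethyl)sulfonyl]oxy}prop-2-enoate | COC(=O)/C(OCOC)=C(\OS(=O)(=O)C(F)(F)F)c1ccc(OC)cc1
F7 | step 9 | 3,5,7-trihydroxy-2-(4-methoxyphenyl)-4H-chromen-4-one | COc1ccc(-c2oc3cc(O)cc(O)c3c(=O)c2O)cc1
F8 | step 9 | 2-(4-methoxyphenyl)-4-oxo-4H-chromene-3,5,7-triyl triacetate | COc1ccc(-c2oc3cc(OC(C)=O)cc(OC(C)=O)c3c(=O)c2OC(C)=O)cc1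
F9 | step 9 | 2-(4-methoxyphenyl)-7-[(3-methylbut-2-en-1-yl)oxy]-4-oxo-4H-chromene-3,5-diyl diacetate | COc1ccc(-c2oc3cc(OCC=C(C)C)cc(OC(C)=O)c3c(=O)c2OC(C)=O)cc1
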